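**Retrosynthetic overview**

1. Glaucolide K ⇐ macrocyclic butenolide 20 by C8 methacrylation, C1/C13 acetylation and, last, peripheral epoxidation of the 4E-alkene (epoxide ring formed last).
2. 20 ⇐ acyclic ynal ester 18 in one operation: a nickel-catalysed methylative alkyne–aldehyde coupling forms C5–C6 and C4–C15 and closes the ten-membered ring A; the C6 alkoxide then closes ring B (butenolide) on C12.
3. Enabling feature: C6 is an allylic carbinol carbon lying between the C4(C15)=C5 unit latent in the epoxide (C15 cis to C6) and the tetrasubstituted C7=C11 bond of ring B, which holds O6 beside the C12 carbonyl. A terminal C4≡C5 alkyne, a C6 aldehyde and a methyl donor therefore suffice.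
4. 18 ⇐ 2-silyl-3,4-disubstituted furan 14 (singlet oxygen unmasks the Z-4-oxo-enoate; silicon on C12 fixes the regiochemistry) ⇐ furyl dianion 10 + cis-lactone 9 (C7–C8 bond), with C8 set by CBS reduction.
5. 9 ⇐ 5-(trimethylsilyl)pent-4-ynal by (Z)-crotylboration (C1, C10), hydroboration and oxidative lactonisation; 3 ⇐ furan-3-ylmethanol by silylation and retro-Brook shift.

Key step: step 13

Remark: locants C1–C15 are those of the germacranolide skeleton of the target (C1 acetoxy carbinol, C4–C5 epoxide, C6 lactone carbinol, C7=C11, C8 methacrylate carbinol, C10 methyl-bearing carbon, C12 lactone carbonyl, C13 acetoxymethyl, C14 and C15 methyls).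

Assumption: the (Z)-crotylborane made from (+)-Ipc2BOMe, i.e. from (−)-α-pinene, is taken to give the (S)-carbinol with aliphatic aldehydes; if the sense were opposite, the antipodal reagent would be used.

**Route**

Step 1
Reactants: 1 furan-3-ylmethanol
Product: 2 tert-butyl(furan-3-ylmethoxy)dimethylsilane
Conditions: TBSCl, imidazole, CH2Cl2, 0 °C to rt
Reagents that add atoms: tert-butyldimethylsilyl chloride, CC(C)(C)[Si](C)(C)Cl
Why: Standard imidazole-promoted silyl ether formation on a primary alcohol, with no stereocentre involved.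

Step 2
Reactants: 2 tert-butyl(furan-3-ylmethoxy)dimethylsilane
Product: 3 [2-(tert-butyldimethylsilyl)furan-3-yl]methanol
Conditions: n-BuLi, HMPA, THF, −78 °C to 0 °C; then aq NH4Cl
Reagents that add atoms: none
Why: Lithiation at the furan α-position next to the silyloxymethyl group is followed by an anionic 1,4 O→C silyl shift (retro-Brook rearrangement), a known entry to 2-silyl-3-(hydroxymethyl)furans that puts silicon on the future lactone carbonyl carbon C12.

Step 3
Reactants: 4 5-(trimethylsilyl)pent-4-yn-1-ol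
Product: 5 5-(trimethylsilyl)pent-4-ynal
Conditions: 2,2,6,6-tetramethylpiperidin-1-oxyl (TEMPO, 10 mol %), PhI(OAc)2, CH2Cl2, rt
Reagents that add atoms: none
Why: Oxoammonium (TEMPO/PhI(OAc)2) oxidation should stop at the aldehyde and leave the silylalkyne untouched.

Step 4
Reactants: 5 5-(trimethylsilyl)pent-4-ynal
Product: 6 (3S,4S)-3-methyl-8-(trimethylsilyl)oct-1-en-7-yn-4-ol
Conditions: (Z)-crotyl-B(Ipc)2 (preformed from cis-2-butene, KOt-Bu, n-BuLi, (+)-Ipc2BOMe, BF3·OEt2), THF/Et2O, −78 °C; then NaBO3·4H2O, THF/H2O, rt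
Reagents that add atoms: (Z)-crotyldiisopinocampheylborane, C/C=C\CB([C@H]1C[C@H]2C[C@@H]([C@@H]1C)C2(C)C)[C@H]1C[C@H]2C[C@@H]([C@@H]1C)C2(C)C
Why: Brown asymmetric crotylboration through a closed chair transition state, in which the Z-crotyl geometry gives the syn C10-methyl/C1-hydroxyl pair and the Ipc ligands set the absolute configuration (1S,10S).

Step 5
Reactants: 6 (3S,4S)-3-methyl-8-(trimethylsilyl)oct-1-en-7-yn-4-ol
Product: 7 (3S,4S)-3-methyl-8-(trimethylsilyl)oct-7-yne-1,4-diol
Conditions: 9-BBN (2.2 equiv), THF, 0 °C to rt; then 30 % H2O2, aq NaOAc, 0 °C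
Reagents that add atoms: hydrogen peroxide, OO
Why: Anti-Markovnikov hydroboration–oxidation with 9-BBN should be selective for the monosubstituted alkene over the silyl-capped alkyne and creates C8 as a primary alcohol without touching C1 or C10.

Step 6
Reactants: 7 (3S,4S)-3-methyl-8-(trimethylsilyl)oct-7-yne-1,4-diol
Product: 9 (4S,5S)-4-methyl-5-[4-(trimethylsilyl)but-3-yn-1-yl]oxolan-2-one (cis-lactone), via lactol 8 (not isolated)
Conditions: TEMPO (20 mol %), PhI(OAc)2 (2.5 equiv), CH2Cl2, rt
Reagents that add atoms: none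
Why: Oxidative lactonisation of a 1,4-diol, in which only the primary alcohol is oxidised, the aldehyde closes on the C1 hydroxyl and the lactol is oxidised again, so that C8 becomes an acyl donor and C1 is masked.

Step 7
Reactants: 3 [2-(tert-butyldimethylsilyl)furan-3-yl]methanol; 9 cis-lactone
Product: 11 (3S,4S)-1-[5-(tert-butyldimethylsilyl)-4-(hydroxymethyl)furan-3-yl]-4-hydroxy-3-methyl-8-(trimethylsilyl)oct-7-yn-1-one, via dilithiated furan 10 (not isolated)
Conditions: 3, n-BuLi (2.2 equiv), DME, 0 °C; then 9, THF, −78 °C; aq NH4Cl at −78 °C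
Reagents that add atoms: none
Why: Alkoxide-directed lithiation of 2-silyl-3-furanmethanols occurs at the β-position C7 because silicon blocks the neighbouring α-position, and acylation of the aryllithium by the γ-lactone should stop at the ketone because the lactol alkoxide persists at −78 °C.

Step 8
Reactants: 11 keto diol
Product: 12 (3S,4S)-4-[(tert-butyldimethylsilyl)oxy]-1-[5-(tert-butyldimethylsilyl)-4-{[(tert-butyldimethylsilyl)oxy]methyl}furan-3-yl]-3-methyl-8-(trimethylsilyl)oct-7-yn-1-one
Conditions: TBSCl (3 equiv), imidazole, DMF, rt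
Reagents that add atoms: tert-butyldimethylsilyl chloride, CC(C)(C)[Si](C)(C)Cl
Why: Silyl ether formation traps the open hydroxy ketone out of its lactol equilibrium and protects with one reagent the two oxygens (C1, C13) that later become the acetates.

Step 9
Reactants: 12 bis-silyl ether ketone
Product: 13 (1S,3S,4S)-4-[(tert-butyldimethylsilyl)oxy]-1-[5-(tert-butyldimethylsilyl)-4-{[(tert-butyldimethylsilyl)oxy]methyl}furan-3-yl]-3-methyl-8-(trimethylsilyl)oct-7-yn-1-ol
Conditions: (R)-1-methyl-3,3-diphenyltetrahydro-1H,3H-pyrrolo[1,2-c][1,3,2]oxazaborole (20 mol %), BH3·SMe2, THF, −30 °C; then MeOH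
Reagents that add atoms: none
Why: Corey–Bakshi–Shibata reduction of the aryl alkyl ketone, in which the furyl group acts as the large and the C9 methylene as the small substituent, so that the (R)-catalyst should deliver hydride to the face giving the (8S)-carbinol under reagent control.

Step 10
Reactants: 13 silylalkyne
Product: 14 (1S,3S,4S)-4-[(tert-butyldimethylsilyl)oxy]-1-[5-(tert-butyldimethylsilyl)-4-{[(tert-butyldimethylsilyl)oxy]methyl}furan-3-yl]-3-methyloct-7-yn-1-ol
Conditions: K2CO3, MeOH, rt
Reagents that add atoms: none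
Why: Mild methanolytic protiodesilylation of the alkynyl C–Si bond should spare the TBS ethers and the aryl C–Si bond.

Step 11
Reactants: 14 terminal alkyne furan
Product: 17 5-hydroxy-3-{[(tert-butyldimethylsilyl)oxy]methyl}-4-[(1S,3S,4S)-4-[(tert-butyldimethylsilyl)oxy]-1-hydroxy-3-methyloct-7-yn-1-yl]furan-2(5H)-one (both C6 lactol epimers), via furan endoperoxide 15 (not isolated), via silyl ester aldehyde 16 (not isolated)
Conditions: O2, 5,10,15,20-tetraphenylporphyrin (1 mol %), visible light, CH2Cl2, −78 °C; then wet silica gel, rt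
Reagents that add atoms: dioxygen, O=O
Why: Silyl-directed photooxygenation of a 2-silylfuran, in which [4+2] addition of singlet oxygen and a 1,2-silyl shift in the endoperoxide place the acid at the silicon-bearing carbon C12 and the aldehyde at C6, while the alkyne is inert to singlet oxygen.

Step 12
Reactants: 17 γ-hydroxybutenolide
Product: 18 methyl (2Z,4S,6S,7S)-7-[(tert-butyldimethylsilyl)oxy]-2-{[(tert-butyldimethylsilyl)oxy]methyl}-3-formyl-4-hydroxy-6-methylundec-2-en-10-ynoate
Conditions: TMSCHN2 (1.3 equiv), toluene/MeOH 4:1, 0 °C; then AcOH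
Reagents that add atoms: (trimethylsilyl)diazomethane, C[Si](C)(C)C=[N+]=[N-]
Why: Esterification of the ring-opened carboxylic acid tautomer of the pseudo-acid with a diazoalkane should drain both lactol epimers into the open Z-4-oxo-enoate and so free the C6 aldehyde.

Step 13
Reactants: 18 ynal ester
Product: 20 (1S,4E,6R,8S,10S)-1,13-bis[(tert-butyldimethylsilyl)oxy]-8-hydroxygermacra-4,7(11)-dien-12,6-olide, via macrocyclic hydroxy ester 19 (not isolated)
Conditions: Ni(cod)2 (20 mol %), Me2Zn (5 equiv), THF, 0 °C, syringe-pump addition of 18 (final 2 mM); then aq NH4Cl; pyridinium p-toluenesulfonate (cat.), CH2Cl2, rt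
Reagents that add atoms: dimethylzinc, C[Zn]C
Why: Proposed new method: Me2Zn first turns the C8 hydroxyl into a methylzinc alkoxide that chelates the C6 aldehyde oxygen, zerovalent nickel then joins the terminal alkyne carbon C5 to the aldehyde carbon C6 by oxidative cyclisation to an oxanickelacyclopentene of divalent nickel (Ni bound to C4 and O6), methyl transfer from zinc and C4–CH3 reductive elimination place the C15 methyl cis to C6, and the C6 zinc alkoxide finally attacks the cis-held C12 methyl ester. The closest known reactions are the nickel-catalysed alkylative cyclisation and three-component coupling of aldehydes, alkynes and organozincs (small rings and intermolecular cases) and the nickel-catalysed reductive macrocyclisation of terminal ynals to endocyclic E-allylic alcohols; their combination on a ten-membered ring is the new element. Ring A closes 10-endo-dig at the alkyne (exo-trig at the aldehyde) and ring B closes by 5-exo-trig acyl substitution. The only new stereocentre, C6, is controlled by C8: the six-membered zinc chelate O8–C8–C7–C6–O6 makes the closing ring a bridged bicycle in which C9 and C5 must leave the chelate on the same face, which is the 6,8-cis-dioxygenated (6R,8S) arrangement of 20, and the 4E geometry follows from syn addition across the alkyne. The step needs bond formation at the terminal rather than the internal alkyne carbon (the usual preference of terminal alkynes with ligand-free or small-ligand nickel), 1,2-reaction of the aldehyde rather than conjugate reaction (both β-carbons of the oxo-enoate are fully substituted and the crowded aldehyde is twisted out of conjugation) and methyl transfer without reduction (methyl has no β-hydrogen), while high dilution holds back oligomers.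

Step 14
Reactants: 20 macrocyclic hydroxy butenolide
Product: 21 (1S,4E,6R,8S,10S)-1,13-bis[(tert-butyldimethylsilyl)oxy]-8-(methacryloyloxy)germacra-4,7(11)-dien-12,6-olide
Conditions: methacrylic anhydride, Et3N, 4-(dimethylamino)pyridine (10 mol %), CH2Cl2, 0 °C to rt
Reagents that add atoms: methacrylic anhydride, C=C(C)C(=O)OC(=O)C(C)=C
Why: Nucleophile-catalysed acyl transfer to the only free hydroxyl should install the methacrylate with retention at C8.

Step 15
Reactants: 21 bis-silyl ether
Product: 22 (1S,4E,6R,8S,10S)-1,13-dihydroxy-8-(methacryloyloxy)germacra-4,7(11)-dien-12,6-olide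
Conditions: HF·pyridine, pyridine/THF, 0 °C to rt
Reagents that add atoms: none
Why: Buffered fluoride cleavage of both TBS ethers is non-basic and should leave the butenolide (acidic H6), the methacrylate and the 4E-alkene intact.

Step 16
Reactants: 22 diol
Product: 23 (1S,4E,6R,8S,10S)-1,13-diacetoxy-8-(methacryloyloxy)germacra-4,7(11)-dien-12,6-olide
Conditions: Ac2O, pyridine, 4-(dimethylamino)pyridine (5 mol %), CH2Cl2, 0 °C
Reagents that add atoms: acetic anhydride, CC(=O)OC(C)=O
Why: Standard acetylation of the primary C13 and secondary C1 alcohols under mild amine base.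

Step 17
Reactants: 23 diacetate
Product: 24 glaucolide K, (1S,4R,5R,6S,8S,10S)-1,13-diacetoxy-4,5-epoxy-8-(methacryloyloxy)germacr-7(11)-en-12,6-olide
Conditions: mCPBA, NaHCO3, CH2Cl2, 0 °C
Reagents that add atoms: 3-chloroperoxybenzoic acid, OOC(=O)c1cccc(Cl)c1
Why: Prilezhaev epoxidation should touch only the electron-rich trisubstituted C4=C5 bond, and because allylic 1,3-strain with the C15 methyl holds H6 in the alkene plane with ring atom C7 on the inner face, the peracid should approach the peripheral face syn to O6 and give the (4R,5R)-epoxide (the 4α,5β arrangement of parthenolide-type lactones).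

**Compound list**

1 | furan-3-ylmethanol | OCc1ccoc1 | starting material
2 | tert-butyl(furan-3-ylmethoxy)dimethylsilane | CC(C)(C)[Si](C)(C)OCc1ccoc1 | intermediate
3 | [2-(tert-butyldimethylsilyl)furan-3-yl]methanol | OCc1ccoc1[Si](C)(C)C(C)(C)C | intermediate
4 | 5-(trimethylsilyl)pent-4-yn-1-ol | C[Si](C)(C)C#CCCCO | starting material
5 | 5-(trimethylsilyl)pent-4-ynal | C[Si](C)(C)C#CCCC=O | intermediate
6 | (3S,4S)-3-methyl-8-(trimethylsilyl)oct-1-en-7-yn-4-ol | C=C[C@H](C)[C@@H](O)CCC#C[Si](C)(C)C | intermediate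
7 | (3S,4S)-3-methyl-8-(trimethylsilyl)oct-7-yne-1,4-diol | OCC[C@H](C)[C@@H](O)CCC#C[Si](C)(C)C | intermediate
8 | (4S,5S)-4-methyl-5-[4-(trimethylsilyl)but-3-yn-1-yl]oxolan-2-ol (lactol, both anomers) | OC1C[C@H](C)[C@H](CCC#C[Si](C)(C)C)O1 | intermediate
9 | (4S,5S)-4-methyl-5-[4-(trimethylsilyl)but-3-yn-1-yl]oxolan-2-one (cis-lactone) | O=C1C[C@H](C)[C@H](CCC#C[Si](C)(C)C)O1 | intermediate
10 | lithium [2-(tert-butyldimethylsilyl)-4-lithiofuran-3-yl]methanolate | [Li]OCc1c([Li])coc1[Si](C)(C)C(C)(C)C | intermediate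
11 | (3S,4S)-1-[5-(tert-butyldimethylsilyl)-4-(hydroxymethyl)furan-3-yl]-4-hydroxy-3-methyl-8-(trimethylsilyl)oct-7-yn-1-one | OCc1c(C(=O)C[C@H](C)[C@@H](O)CCC#C[Si](C)(C)C)coc1[Si](C)(C)C(C)(C)C | intermediate
12 | (3S,4S)-4-[(tert-butyldimethylsilyl)oxy]-1-[5-(tert-butyldimethylsilyl)-4-{[(tert-butyldimethylsilyl)oxy]methyl}furan-3-yl]-3-methyl-8-(trimethylsilyl)oct-7-yn-1-one | CC(C)(C)[Si](C)(C)OCc1c(C(=O)C[C@H](C)[C@@H](O[Si](C)(C)C(C)(C)C)CCC#C[Si](C)(C)C)coc1[Si](C)(C)C(C)(C)C | intermediate
13 | (1S,3S,4S)-4-[(tert-butyldimethylsilyl)oxy]-1-[5-(tert-butyldimethylsilyl)-4-{[(tert-butyldimethylsilyl)oxy]methyl}furan-3-yl]-3-methyl-8-(trimethylsilyl)oct-7-yn-1-ol | CC(C)(C)[Si](C)(C)OCc1c([C@@H](O)C[C@H](C)[C@@H](O[Si](C)(C)C(C)(C)C)CCC#C[Si](C)(C)C)coc1[Si](C)(C)C(C)(C)C | intermediate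
14 | (1S,3S,4S)-4-[(tert-butyldimethylsilyl)oxy]-1-[5-(tert-butyldimethylsilyl)-4-{[(tert-butyldimethylsilyl)oxy]methyl}furan-3-yl]-3-methyloct-7-yn-1-ol | CC(C)(C)[Si](C)(C)OCc1c([C@@H](O)C[C@H](C)[C@@H](O[Si](C)(C)C(C)(C)C)CCC#C)coc1[Si](C)(C)C(C)(C)C | intermediate
15 | 2,3,7-trioxabicyclo[2.2.1]hept-5-ene endoperoxide of furan 14 (bridgeheads C6 and C12) | CC(C)(C)[Si](C)(C)OCC1=C([C@@H](O)C[C@H](C)[C@@H](O[Si](C)(C)C(C)(C)C)CCC#C)C2OOC1([Si](C)(C)C(C)(C)C)O2 | intermediate
16 | tert-butyldimethylsilyl (2Z,4S,6S,7S)-7-[(tert-butyldimethylsilyl)oxy]-2-{[(tert-butyldimethylsilyl)oxy]methyl}-3-formyl-4-hydroxy-6-methylundec-2-en-10-ynoate | O=C/C([C@@H](O)C[C@H](C)[C@@H](O[Si](C)(C)C(C)(C)C)CCC#C)=C(/CO[Si](C)(C)C(C)(C)C)C(=O)O[Si](C)(C)C(C)(C)C | intermediate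
17 | 5-hydroxy-3-{[(tert-butyldimethylsilyl)oxy]methyl}-4-[(1S,3S,4S)-4-[(tert-butyldimethylsilyl)oxy]-1-hydroxy-3-methyloct-7-yn-1-yl]furan-2(5H)-one (both lactol epimers) | OC1OC(=O)C(CO[Si](C)(C)C(C)(C)C)=C1[C@@H](O)C[C@H](C)[C@@H](O[Si](C)(C)C(C)(C)C)CCC#C | intermediate
18 | methyl (2Z,4S,6S,7S)-7-[(tert-butyldimethylsilyl)oxy]-2-{[(tert-butyldimethylsilyl)oxy]methyl}-3-formyl-4-hydroxy-6-methylundec-2-en-10-ynoate | O=C/C([C@@H](O)C[C@H](C)[C@@H](O[Si](C)(C)C(C)(C)C)CCC#C)=C(/CO[Si](C)(C)C(C)(C)C)C(=O)OC | intermediate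
19 | methyl (1S,4E,6R,7(11)Z,8S,10S)-1,13-bis[(tert-butyldimethylsilyl)oxy]-6,8-dihydroxygermacra-4,7(11)-dien-12-oate (formed as its zinc alkoxide) | COC(=O)/C(CO[Si](C)(C)C(C)(C)C)=C1/[C@@H](O)C[C@H](C)[C@@H](O[Si](C)(C)C(C)(C)C)CC/C(C)=C/[C@H]1O | intermediate
20 | (1S,4E,6R,8S,10S)-1,13-bis[(tert-butyldimethylsilyl)oxy]-8-hydroxygermacra-4,7(11)-dien-12,6-olide | O[C@H]1C[C@H](C)[C@@H](O[Si](C)(C)C(C)(C)C)CC/C(C)=C/[C@H]2OC(=O)C(CO[Si](C)(C)C(C)(C)C)=C12 | intermediate
21 | (1S,4E,6R,8S,10S)-1,13-bis[(tert-butyldimethylsilyl)oxy]-8-(methacryloyloxy)germacra-4,7(11)-dien-12,6-olide | C=C(C)C(=O)O[C@H]1C[C@H](C)[C@@H](O[Si](C)(C)C(C)(C)C)CC/C(C)=C/[C@H]2OC(=O)C(CO[Si](C)(C)C(C)(C)C)=C12 | intermediate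
22 | (1S,4E,6R,8S,10S)-1,13-dihydroxy-8-(methacryloyloxy)germacra-4,7(11)-dien-12,6-olide | C=C(C)C(=O)O[C@H]1C[C@H](C)[C@@H](O)CC/C(C)=C/[C@H]2OC(=O)C(CO)=C12 | intermediate
23 | (1S,4E,6R,8S,10S)-1,13-diacetoxy-8-(methacryloyloxy)germacra-4,7(11)-dien-12,6-olide | C=C(C)C(=O)O[C@H]1C[C@H](C)[C@@H](OC(C)=O)CC/C(C)=C/[C@H]2OC(=O)C(COC(C)=O)=C12 | intermediate
24 | glaucolide K, (1S,4R,5R,6S,8S,10S)-1,13-diacetoxy-4,5-epoxy-8-(methacryloyloxy)germacr-7(11)-en-12,6-olide | C=C(C)C(=O)O[C@H]1C[C@H](C)[C@@H](OC(C)=O)CC[C@@]2(C)O[C@@H]2[C@H]2OC(=O)C(COC(C)=O)=C12 | target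

**Step count and risks**

Total steps: 17. Longest linear sequence: 15 steps (steps 3 to 17, from 4); the furan branch (steps 1 and 2) joins at step 7.

Steps most likely to fail:

1. Step 13 (proposed new method). Uncatalysed methyl transfer from zinc to the aldehyde may outrun nickel turnover. Bond formation at the internal alkyne carbon would give the nine-membered exocyclic isomer, and alkyne oligomerisation may consume the substrate. The strained E-cyclodecene may not close, or the aldehyde may be attacked on the other face if the zinc chelate is not held. The fallback uses known chemistry, sets out from 14 and comes back at 20. Zirconium-catalysed carboalumination of the terminal alkyne (AlMe3, Cp2ZrCl2, CH2Cl2; then I2) should give the (E)-2-methylvinyl iodide furan F1, with the C15 methyl already in place and cis to iodine. Photooxygenation as in step 11 (the furan reacts far faster with singlet oxygen than the iodoalkene) should give the iodo hydroxybutenolide F2, and TMSCHN2 as in step 12 the iodo oxo-ester F3. An intramolecular Nozaki–Hiyama–Kishi reaction (CrCl2 in excess, NiCl2 2 mol %, DMSO, rt, high dilution) then forms C5–C6 with retention of the alkene geometry, and the chromium alkoxide lactonises onto the methyl ester to give 20. The same C8-alkoxide chelate argument applies to the C6 configuration.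

2. Step 7. The basic aryllithium may enolise the lactone, the lactol alkoxide may collapse early and allow double addition, or proton transfer may simply return 3. The fallback sets out from 9 and comes back at 12. Aminolysis of the lactone with MeNH(OMe)·HCl/AlMe3 should give the hydroxy Weinreb amide F4, and TBSCl/imidazole its silyl ether F5. Dianion 10 then adds once, because the chelated tetrahedral adduct cannot release the ketone before work-up, to give the hydroxymethyl furyl ketone F6. Silylation of the primary alcohol gives 12.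

3. Step 17. Facial selectivity may be poor if a second ring conformer with the alkene plane flipped is populated, so that the peripheral face becomes the one anti to O6. The fallback sets out from 23 and comes back at 24. It replaces substrate control by reagent control: a Shi epoxidation with the D-fructose-derived ketone 1,2:4,5-di-O-isopropylidene-β-D-erythro-2,3-hexodiulo-2,6-pyranose (Oxone, buffered K2CO3, MeCN/dimethoxymethane/H2O, 0 °C). Its known sense for trans-type trisubstituted alkenes corresponds to the (4R,5R) epoxide, and it makes no new compound.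

Further compounds
F1 | step 13 | (1S,3S,4S,7E)-4-[(tert-butyldimethylsilyl)oxy]-1-[5-(tert-butyldimethylsilyl)-4-{[(tert-butyldimethylsilyl)oxy]methyl}furan-3-yl]-8-iodo-3,7-dimethyloct-7-en-1-ol | CC(C)(C)[Si](C)(C)OCc1c([C@@H](O)C[C@H](C)[C@@H](O[Si](C)(C)C(C)(C)C)CC/C(C)=C/I)coc1[Si](C)(C)C(C)(C)C
F2 | step 13 | 5-hydroxy-3-{[(tert-butyldimethylsilyl)oxy]methyl}-4-[(1S,3S,4S,7E)-4-[(tert-butyldimethylsilyl)oxy]-1-hydroxy-8-iodo-3,7-dimethyloct-7-en-1-yl]furan-2(5H)-one (both lactol epimers) | OC1OC(=O)C(CO[Si](C)(C)C(C)(C)C)=C1[C@@H](O)C[C@H](C)[C@@H](O[Si](C)(C)C(C)(C)C)CC/C(C)=C/I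
F3 | step 13 | methyl (2Z,4S,6S,7S,10E)-7-[(tert-butyldimethylsilyl)oxy]-2-{[(tert-butyldimethylsilyl)oxy]methyl}-3-formyl-4-hydroxy-11-iodo-6,10-dimethylundeca-2,10-dienoate | O=C/C([C@@H](O)C[C@H](C)[C@@H](O[Si](C)(C)C(C)(C)C)CC/C(C)=C/I)=C(/CO[Si](C)(C)C(C)(C)C)C(=O)OC
F4 | step 7 | (3S,4S)-4-hydroxy-N-methoxy-N,3-dimethyl-8-(trimethylsilyl)oct-7-ynamide | CON(C)C(=O)C[C@H](C)[C@@H](O)CCC#C[Si](C)(C)C
F5 | step 7 | (3S,4S)-4-[(tert-butyldimethylsilyl)oxy]-N-methoxy-N,3-dimethyl-8-(trimethylsilyl)oct-7-ynamide | CON(C)C(=O)C[C@H](C)[C@@H](O[Si](C)(C)C(C)(C)C)CCC#C[Si](C)(C)C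
F6 | step 7 | (3S,4S)-4-[(tert-butyldimethylsilyl)oxy]-1-[5-(tert-butyldimethylsilyl)-4-(hydroxymethyl)furan-3-yl]-3-methyl-8-(trimethylsilyl)oct-7-yn-1-one | OCc1c(C(=O)C[C@H](C)[C@@H](O[Si](C)(C)C(C)(C)C)CCC#C[Si](C)(C)C)coc1[Si](C)(C)C(C)(C)C
F0 | step 17 | none | none
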